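**Remark (assumption).** The target has no stereocentre and no stereogenic double bond (the prenyl alkene carries two identical methyl groups), so there is no enantiomer to select and the route only has to deliver the constitution. Compounds 1, 3, 6 and 13 are taken as commercially available.

## Retrosynthetic overview

- The acid-labile prenyl ether is installed last, on the 7-OH of 5,7,2',4'-tetrahydroxyisoflavone 12, which comes from tetramethyl ether 11 by global demethylation.
- Ring C (the pyranone) is the only ring formed. It is opened at C4–C4a to a 3-(3,5-dimethoxyphenoxy)-2-(2,4-dimethoxyphenyl)acrylic acid, which closes by intramolecular Friedel–Crafts acylation.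
- The strategy rests on one feature: C4a of ring A lies ortho to the ring oxygen O1 on a phloroglucinol-type ring. The two carbons ortho to the phenoxy oxygen (future C4a and C8) are symmetry-equivalent, so forming C4–C4a involves no regiochemical choice.
- The acrylic acid comes from vinylic substitution of the enol tosylate of methyl α-formyl-(2,4-dimethoxyphenyl)acetate by 3,5-dimethoxyphenol. C2 of the isoflavone comes from methyl formate.
- Rings A and B are bought preformed (3,5-dimethoxyphenol and 2,4-dimethoxyphenylacetic acid); ring C is closed in step 6.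

Key step: step 6

## Route

Step 1
Reactants: 1 2,4-dimethoxyphenylacetic acid
Product: 2 methyl 2-(2,4-dimethoxyphenyl)acetate
Conditions: MeOH, cat. H2SO4, reflux
Reagents that add atoms: methanol, CO
Why: Fischer esterification of an unhindered arylacetic acid, driven by methanol as solvent, with the aryl methyl ethers inert.

Step 2
Reactants: 2 methyl 2-(2,4-dimethoxyphenyl)acetate; 3 methyl formate
Product: 4 methyl (Z)-2-(2,4-dimethoxyphenyl)-3-hydroxyprop-2-enoate (chelated enol form of the α-formyl ester, in equilibrium with its aldehyde tautomer)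
Conditions: NaH, HCO2Me (excess), THF, 0 °C → rt; then cold aq. HCl
Reagents that add atoms: none
Why: Crossed Claisen condensation (C-formylation) of the arylacetate enolate with non-enolisable methyl formate, pulled forward by deprotonation of the acidic α-formyl ester as it forms.

Step 3
Reactants: 4 methyl (Z)-2-(2,4-dimethoxyphenyl)-3-hydroxyprop-2-enoate
Product: 5 methyl (E)-2-(2,4-dimethoxyphenyl)-3-(tosyloxy)prop-2-enoate
Conditions: TsCl, N-methylimidazole, Et3N, MeCN, 0 °C
Reagents that add atoms: p-toluenesulfonyl chloride, Cc1ccc(cc1)S(=O)(=O)Cl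
Why: O-sulfonylation of the enol through the N-sulfonylimidazolium species under non-chelating amine-base conditions should favour the (E)-enol tosylate, and the geometry is not critical for what follows.

Step 4
Reactants: 5 methyl (E)-2-(2,4-dimethoxyphenyl)-3-(tosyloxy)prop-2-enoate; 6 3,5-dimethoxyphenol
Product: 7 methyl (E)-3-(3,5-dimethoxyphenoxy)-2-(2,4-dimethoxyphenyl)prop-2-enoate
Conditions: K2CO3, DMF, rt → 40 °C
Reagents that add atoms: none
Why: Nucleophilic vinylic substitution by addition–elimination, in which the phenoxide oxygen adds to the unhindered β-CH of the acrylate and the ester- and aryl-stabilised carbanion expels tosylate, the (E)-isomer (aryloxy trans to the ester) being expected as for related β-alkoxyacrylates.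

Step 5
Reactants: 7 methyl (E)-3-(3,5-dimethoxyphenoxy)-2-(2,4-dimethoxyphenyl)prop-2-enoate
Product: 8 (E)-3-(3,5-dimethoxyphenoxy)-2-(2,4-dimethoxyphenyl)prop-2-enoic acid
Conditions: LiOH·H2O, THF/MeOH/H2O, rt; then cold aq. HCl to pH 2–3
Reagents that add atoms: lithium hydroxide, [Li+].[OH-]
Why: Ester saponification (BAc2) at room temperature, the usual way 3-aryloxyacrylic esters are converted into their acids, in which attack at the ester carbonyl outpaces hydroxide addition to the donor-deactivated C3.

Step 6
Reactants: 8 (E)-3-(3,5-dimethoxyphenoxy)-2-(2,4-dimethoxyphenyl)prop-2-enoic acid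
Product: 11 5,7-dimethoxy-3-(2,4-dimethoxyphenyl)-4H-chromen-4-one, via (Z)-acrylic acid 9 (not isolated), via acylium ion 10 (not isolated)
Conditions: P2O5–MeSO3H (1:10 w/w), 25 → 50 °C; ice-water quench
Reagents that add atoms: none
Why: This is the acid-mediated closure of a 3-aryloxyacrylic acid to a chromone, an intramolecular Friedel–Crafts acylation, applied here to an α-aryl acid. In P2O5/MeSO3H the push–pull enol ether loses its geometric integrity (reversible protonation at C2 and the ketene–oxocarbenium character of the activated acid), so the isolated (E)-acid 8 passes into (Z)-acid 9, whose carboxyl group is dehydrated to acylium ion 10 lying cis to the aryloxy group. The acylium carbon (future C4) is attacked by the ring-A carbon ortho to the ether oxygen (future C4a) in an electrophilic aromatic substitution that forms C4–C4a and closes the six-membered pyranone as a 6-exo-dig attack on the C≡O+ unit, and loss of the ring proton gives the aromatic chromen-4-one at the correct oxidation level. No stereocentre is created. The only selectivity needed is the site of attack on ring A, and the substrate secures it: the two carbons ortho to the phenoxy oxygen are symmetry-equivalent and each is activated by three oxygen substituents, the para carbon cannot reach the acylium carbon, and ring B could do so only through a four-membered ring.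

Step 7
Reactants: 11 5,7-dimethoxy-3-(2,4-dimethoxyphenyl)-4H-chromen-4-one
Product: 12 5,7-dihydroxy-3-(2,4-dihydroxyphenyl)-4H-chromen-4-one
Conditions: BBr3 (excess), CH2Cl2, −78 °C → rt; then MeOH/H2O
Reagents that add atoms: none
Why: Lewis-acid cleavage of aryl methyl ethers by BBr3 (O-coordination, then bromide SN2 at methyl), in which the peri 5-OMe goes first through chelation to C4=O and excess reagent at room temperature should complete the other three without harming the chromone core.

Step 8
Reactants: 12 5,7-dihydroxy-3-(2,4-dihydroxyphenyl)-4H-chromen-4-one; 13 prenyl bromide (1-bromo-3-methylbut-2-ene)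
Product: 14 5-hydroxy-3-(2,4-dihydroxyphenyl)-7-[(3-methylbut-2-en-1-yl)oxy]-4H-chromen-4-one (target)
Conditions: K2CO3 (1.0 equiv), prenyl bromide (1.0 equiv, slow addition), DMF, 0 °C → rt
Reagents that add atoms: none
Why: Williamson etherification under monoanion control, since the 7-OH para to the C4 carbonyl is a vinylogous carboxylic acid and by far the most acidic phenol, the 5-OH is locked in a hydrogen bond to C4=O and the ring-B hydroxyls are ordinary phenols, so one equivalent of base should ionise O7 preferentially and it is alkylated by SN2 at the primary allylic bromide.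

## Compound list

1 | 2,4-dimethoxyphenylacetic acid | COc1ccc(CC(=O)O)c(OC)c1 | starting material
2 | methyl 2-(2,4-dimethoxyphenyl)acetate | COC(=O)Cc1ccc(OC)cc1OC | intermediate
3 | methyl formate | COC=O | starting material
4 | methyl (Z)-2-(2,4-dimethoxyphenyl)-3-hydroxyprop-2-enoate (enol tautomer of the α-formyl ester) | COC(=O)/C(=C\O)c1ccc(OC)cc1OC | intermediate
5 | methyl (E)-2-(2,4-dimethoxyphenyl)-3-(tosyloxy)prop-2-enoate | COC(=O)/C(=C/OS(=O)(=O)c1ccc(C)cc1)c1ccc(OC)cc1OC | intermediate
6 | 3,5-dimethoxyphenol | COc1cc(O)cc(OC)c1 | starting material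
7 | methyl (E)-3-(3,5-dimethoxyphenoxy)-2-(2,4-dimethoxyphenyl)prop-2-enoate | COC(=O)/C(=C/Oc1cc(OC)cc(OC)c1)c1ccc(OC)cc1OC | intermediate
8 | (E)-3-(3,5-dimethoxyphenoxy)-2-(2,4-dimethoxyphenyl)prop-2-enoic acid | OC(=O)/C(=C/Oc1cc(OC)cc(OC)c1)c1ccc(OC)cc1OC | intermediate
9 | (Z)-3-(3,5-dimethoxyphenoxy)-2-(2,4-dimethoxyphenyl)prop-2-enoic acid (reactive geometry, not isolated) | OC(=O)/C(=C\Oc1cc(OC)cc(OC)c1)c1ccc(OC)cc1OC | intermediate
10 | (Z)-3-(3,5-dimethoxyphenoxy)-2-(2,4-dimethoxyphenyl)prop-2-enoylium ion (not isolated) | [O+]#C/C(=C\Oc1cc(OC)cc(OC)c1)c1ccc(OC)cc1OC | intermediate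
11 | 5,7-dimethoxy-3-(2,4-dimethoxyphenyl)-4H-chromen-4-one | COc1ccc(-c2coc3cc(OC)cc(OC)c3c2=O)c(OC)c1 | intermediate
12 | 5,7-dihydroxy-3-(2,4-dihydroxyphenyl)-4H-chromen-4-one | O=c1c(-c2ccc(O)cc2O)coc2cc(O)cc(O)c12 | intermediate
13 | prenyl bromide (1-bromo-3-methylbut-2-ene) | CC(C)=CCBr | starting material
14 | 5-hydroxy-3-(2,4-dihydroxyphenyl)-7-[(3-methylbut-2-en-1-yl)oxy]-4H-chromen-4-one | CC(C)=CCOc1cc(O)c2c(=O)c(-c3ccc(O)cc3O)coc2c1 | target

## Step count

Total steps: 8. Longest linear sequence: 8 (from 2,4-dimethoxyphenylacetic acid 1).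

## Steps most likely to fail

**Step 6 (key ring closure).** The E→Z equilibration may be too slow compared with protodecarboxylation of the C2-protonated enol ether. The electron-rich rings may also be sulfonylated or acylated intermolecularly in the strongly acidic medium.
Fallback: setting out from acid 8, the enol-ether double bond is hydrogenated (H2, Pd/C, EtOAc) to racemic 3-(3,5-dimethoxyphenoxy)-2-(2,4-dimethoxyphenyl)propanoic acid F1, which has no geometric requirement and no vinylogous decarboxylation path. Trifluoroacetic anhydride in CH2Cl2 (0 °C → rt) then forms the same C4–C4a bond by mixed-anhydride Friedel–Crafts acylation, giving racemic 5,7-dimethoxy-3-(2,4-dimethoxyphenyl)chroman-4-one F2. DDQ in refluxing dioxane dehydrogenates C2–C3 and rejoins the route at 11.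

**Step 8 (7-O-prenylation).** Ionisation may not be fully selective, which would lead to alkylation at O4' or O2', double alkylation, or C-prenylation at C6/C8.
Fallback: setting out from tetraol 12, peracetylation (Ac2O, pyridine) gives 5,7-diacetoxy-3-(2,4-diacetoxyphenyl)-4H-chromen-4-one F3. Thiophenol/imidazole in NMP at 0 °C removes only the 7-acetate, whose phenoxide is the best leaving group, to give 5-acetoxy-3-(2,4-diacetoxyphenyl)-7-hydroxy-4H-chromen-4-one F4. A Mitsunobu etherification with 3-methylbut-2-en-1-ol (PPh3, DIAD, THF, 0 °C) alkylates the single free phenol to 5-acetoxy-3-(2,4-diacetoxyphenyl)-7-[(3-methylbut-2-en-1-yl)oxy]-4H-chromen-4-one F5. Methanolysis (cat. K2CO3, MeOH, rt), to which the prenyl ether is inert, then arrives at 14.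

**Step 4 (vinylic substitution).** The phenoxide may attack the sulfonyl sulfur of the enol tosylate (tosyl transfer) instead of C3, or the ambident phenoxide may react through a ring carbon.
Fallback: setting out from enol 4, Ph3P·Br2/Et3N in CH2Cl2 converts the enol into methyl 3-bromo-2-(2,4-dimethoxyphenyl)prop-2-enoate F6 (E/Z mixture expected, geometry immaterial). This bromide has no sulfur electrophile. It is joined to phenol 6 by a copper-catalysed Ullmann-type vinyl C–O coupling (CuI, N,N-dimethylglycine, Cs2CO3, dioxane, 80 °C), which enforces bonding through oxygen, and the route is rejoined at 7.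

## Further compounds

F1 | step 6 | racemic 3-(3,5-dimethoxyphenoxy)-2-(2,4-dimethoxyphenyl)propanoic acid | OC(=O)C(COc1cc(OC)cc(OC)c1)c1ccc(OC)cc1OC
F2 | step 6 | racemic 5,7-dimethoxy-3-(2,4-dimethoxyphenyl)chroman-4-one | COc1ccc(C2COc3cc(OC)cc(OC)c3C2=O)c(OC)c1
F3 | step 8 | 5,7-diacetoxy-3-(2,4-diacetoxyphenyl)-4H-chromen-4-one | CC(=O)Oc1ccc(-c2coc3cc(OC(C)=O)cc(OC(C)=O)c3c2=O)c(OC(C)=O)c1
F4 | step 8 | 5-acetoxy-3-(2,4-diacetoxyphenyl)-7-hydroxy-4H-chromen-4-one | CC(=O)Oc1ccc(-c2coc3cc(O)cc(OC(C)=O)c3c2=O)c(OC(C)=O)c1
F5 | step 8 | 5-acetoxy-3-(2,4-diacetoxyphenyl)-7-[(3-methylbut-2-en-1-yl)oxy]-4H-chromen-4-one | CC(=O)Oc1ccc(-c2coc3cc(OCC=C(C)C)cc(OC(C)=O)c3c2=O)c(OC(C)=O)c1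
F6 | step 4 | methyl 3-bromo-2-(2,4-dimethoxyphenyl)prop-2-enoate (E/Z mixture, E drawn) | COC(=O)/C(=C/Br)c1ccc(OC)cc1OC
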